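**Retrosynthetic overview**
- The ArCH2–Ar bond is cut last-but-one: a phenolic Mannich base of the 6-methylflavan releases an ortho-quinone methide, and a C6-bromo-blocked 7-hydroxy-5-methoxyflavan (only C8 free) adds to it in a Michael reaction. The bromine is then removed.
- Both flavan halves come from one intermediate, methyl (2S)-7-hydroxy-5-methoxy-2-phenylchromane-8-carboxylate. Its C8 ester forces substitution to C6 (Mannich/hydride gives CH3, NBS gives Br) and is then lost as CO2.
- That ester comes from Mitsunobu ring closure (inversion) of an (R)-1-phenyl-3-arylpropan-1-ol, made by asymmetric transfer hydrogenation of the ketone from a Claisen–Schmidt aldol of a benzaldehyde with acetophenone.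
- The benzaldehyde comes from methyl 2,4,6-trihydroxybenzoate by 4-O-methylation, formylation and benzylation.
- Ring order: both aromatic rings are bought; the pyran ring is closed once (step 7) and serves both halves; no ring is formed afterwards.

Assumption: the catalogue number is taken to mean exactly the given SMILES, i.e. the (2S,2'S) 8,8'-methylene-linked biflavan; methyl 2,4,6-trihydroxybenzoate and acetophenone are taken as the commercial starting materials.

**Route**

Step 1
Reactants: 1 methyl 2,4,6-trihydroxybenzoate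
Product: 2 methyl 2,6-dihydroxy-4-methoxybenzoate
Conditions: Me2SO4 (1.0 equiv), K2CO3 (1.0 equiv), acetone, 0 °C to rt
Reagents that add atoms: dimethyl sulfate COS(=O)(=O)OC
Why: Williamson O-methylation in which the 4-OH, the only hydroxyl not hydrogen-bonded to the ester and the most acidic, is alkylated selectively by one equivalent of base and electrophile.

Step 2
Reactants: 2 methyl 2,6-dihydroxy-4-methoxybenzoate
Product: 4 methyl 3-formyl-2,6-dihydroxy-4-methoxybenzoate, via α-chloro ether 3 (not isolated)
Conditions: Cl2CHOMe (1.2 equiv), TiCl4 (3 equiv), CH2Cl2, 0 °C to rt; then 1 M HCl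
Reagents that add atoms: dichloromethyl methyl ether COC(Cl)Cl; water O
Why: Rieche formylation ortho to a titanium-bound phenoxide, where C3 and C5 are equivalent by symmetry so only one mono-aldehyde can form and the first formyl group deactivates the ring against a second.

Step 3
Reactants: 4 methyl 3-formyl-2,6-dihydroxy-4-methoxybenzoate
Product: 5 methyl 2,6-bis(benzyloxy)-3-formyl-4-methoxybenzoate
Conditions: BnBr (2.5 equiv), K2CO3 (3 equiv), Bu4NI (cat.), DMF, 60 °C
Reagents that add atoms: benzyl bromide BrCc1ccccc1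
Why: Williamson etherification masks both phenols so the aldehyde is not deactivated as a phenoxide in the aldol step, and benzyl is chosen because it leaves during the hydrogenation of step 5.

Step 4
Reactants: 5 methyl 2,6-bis(benzyloxy)-3-formyl-4-methoxybenzoate; 6 acetophenone
Product: 8 methyl 2,6-bis(benzyloxy)-4-methoxy-3-[(1E)-3-oxo-3-phenylprop-1-en-1-yl]benzoate, via aldol adduct 7 (not isolated)
Conditions: 6 (1.2 equiv), KOH (3 equiv), MeOH/THF, rt, 24 h
Reagents that add atoms: none
Why: Claisen–Schmidt crossed aldol condensation of a non-enolisable aldehyde with the acetophenone enolate followed by E1cB dehydration to the E-enone, while the di-ortho-substituted methyl ester resists saponification at rt.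

Step 5
Reactants: 8 methyl 2,6-bis(benzyloxy)-4-methoxy-3-[(1E)-3-oxo-3-phenylprop-1-en-1-yl]benzoate
Product: 9 methyl 2,6-dihydroxy-4-methoxy-3-(3-oxo-3-phenylpropyl)benzoate
Conditions: H2 (1 atm), 10% Pd/C, EtOAc/MeOH (1:1), rt; stopped after uptake of 3 equiv H2
Reagents that add atoms: none
Why: Heterogeneous catalytic hydrogenation saturates the enone C=C and hydrogenolyses both aryl benzyl ethers, whereas the aryl ketone and the ester react far more slowly under neutral conditions at 1 atm.

Step 6
Reactants: 9 methyl 2,6-dihydroxy-4-methoxy-3-(3-oxo-3-phenylpropyl)benzoate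
Product: 10 methyl 2,6-dihydroxy-3-[(3R)-3-hydroxy-3-phenylpropyl]-4-methoxybenzoate
Conditions: RuCl(p-cymene)[(R,R)-TsDPEN] (1 mol%), HCO2H/Et3N (5:2), DMF, 35 °C
Reagents that add atoms: none
Why: Noyori–Ikariya asymmetric transfer hydrogenation of an aryl alkyl ketone tolerates free phenols, and the (R,R)-catalyst gives the (R)-benzylic alcohol (same sense as for acetophenone) in typically 95% ee or better.

Step 7
Reactants: 10 methyl 2,6-dihydroxy-3-[(3R)-3-hydroxy-3-phenylpropyl]-4-methoxybenzoate
Product: 11 methyl (2S)-7-hydroxy-5-methoxy-2-phenylchromane-8-carboxylate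
Conditions: PPh3 (1.5 equiv), DIAD (1.5 equiv), THF (0.02 M), 0 °C to rt
Reagents that add atoms: none
Why: Intramolecular Mitsunobu etherification in which the only phenol ortho to the side chain displaces the activated benzylic oxygen by SN2 with inversion, turning the (R)-carbinol into the (2S)-chromane.

Step 8
Reactants: 11 methyl (2S)-7-hydroxy-5-methoxy-2-phenylchromane-8-carboxylate
Product: 12 methyl (2S)-6-[(dimethylamino)methyl]-7-hydroxy-5-methoxy-2-phenylchromane-8-carboxylate
Conditions: CH2=NMe2+ I− (1.5 equiv), K2CO3 (2 equiv), MeCN, rt to 50 °C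
Reagents that add atoms: N,N-dimethylmethyleneiminium iodide C=[N+](C)C.[I-]
Why: Mannich aminomethylation of the phenol with a preformed iminium ion can only occur at C6, ortho to the hydroxyl, because C8 carries the ester.

Step 9
Reactants: 12 methyl (2S)-6-[(dimethylamino)methyl]-7-hydroxy-5-methoxy-2-phenylchromane-8-carboxylate
Product: 15 methyl (2S)-7-hydroxy-5-methoxy-6-methyl-2-phenylchromane-8-carboxylate, via quaternary ammonium iodide 13 (not isolated), via ortho-quinone methide 14 (not isolated)
Conditions: MeI (5 equiv), MeCN, rt; evaporate; NaBH4 (5 equiv), EtOH/THF, 0 to 50 °C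
Reagents that add atoms: none
Why: Reductive deamination in which N-quaternisation makes the amine a leaving group, the phenoxide expels NMe3 to an ortho-quinone methide and borohydride adds hydride in conjugate fashion to leave the C6 methyl, the hindered chelated ester being inert to NaBH4.

Step 10
Reactants: 15 methyl (2S)-7-hydroxy-5-methoxy-6-methyl-2-phenylchromane-8-carboxylate
Product: 17 (2S)-5-methoxy-6-methyl-2-phenylchroman-7-ol, via carboxylic acid 16 (not isolated)
Conditions: KOH (10 equiv), DMSO/H2O (4:1), 110 °C; then 1 M HCl to pH 3, 60 °C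
Reagents that add atoms: none
Why: Saponification followed by protodecarboxylation, which is easy for a 2-hydroxy-4,6-dialkoxybenzoic acid because ipso protonation is supported by three oxygen donors, and C2 has no acidifying group so its configuration is untouched.

Step 11
Reactants: 17 (2S)-5-methoxy-6-methyl-2-phenylchroman-7-ol
Product: 18 (2S)-8-[(dimethylamino)methyl]-5-methoxy-6-methyl-2-phenylchroman-7-ol
Conditions: CH2=NMe2+ I− (1.1 equiv), K2CO3 (1.5 equiv), CH2Cl2, 0 °C to rt
Reagents that add atoms: N,N-dimethylmethyleneiminium iodide C=[N+](C)C.[I-]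
Why: Mannich reaction at C8, the only unsubstituted position of this electron-rich phenol, gives a single stable regioisomer, and the preformed iminium ion avoids the symmetrical diarylmethane.

Step 12
Reactants: 11 methyl (2S)-7-hydroxy-5-methoxy-2-phenylchromane-8-carboxylate
Product: 19 methyl (2S)-6-bromo-7-hydroxy-5-methoxy-2-phenylchromane-8-carboxylate
Conditions: NBS (1.05 equiv), MeCN, 0 °C, dark
Reagents that add atoms: N-bromosuccinimide O=C1CCC(=O)N1Br
Why: Electrophilic aromatic bromination goes to C6, the only free position of the activated ring, and ionic conditions in the dark leave the benzylic C–H bonds alone.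

Step 13
Reactants: 19 methyl (2S)-6-bromo-7-hydroxy-5-methoxy-2-phenylchromane-8-carboxylate
Product: 21 (2S)-6-bromo-5-methoxy-2-phenylchroman-7-ol, via carboxylic acid 20 (not isolated)
Conditions: KOH (10 equiv), DMSO/H2O (4:1), 110 °C; then 1 M HCl to pH 3, 60 °C
Reagents that add atoms: none
Why: Saponification and protodecarboxylation as in step 10 free C8, while the aryl bromide, which has no ortho hydrogen and sits on an electron-rich ring, is inert to hydroxide.

Step 14
Reactants: 18 (2S)-8-[(dimethylamino)methyl]-5-methoxy-6-methyl-2-phenylchroman-7-ol; 21 (2S)-6-bromo-5-methoxy-2-phenylchroman-7-ol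
Product: 23 (2S)-6-bromo-8-{[(2S)-7-hydroxy-5-methoxy-6-methyl-2-phenylchroman-8-yl]methyl}-5-methoxy-2-phenylchroman-7-ol, via ortho-quinone methide 22 (not isolated)
Conditions: 18 (1.0 equiv), 21 (1.3 equiv), toluene (0.05 M), 110 °C, N2 sweep, 12 h
Reagents that add atoms: none
Why: Thermal loss of Me2NH from the phenolic Mannich base gives an ortho-quinone methide, to which phenol 21 adds through C8, its only free ring carbon, in a Michael addition that re-aromatises the ring; neither partner can self-condense or react twice, and no stereocentre is formed.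

Step 15
Reactants: 23 (2S)-6-bromo-8-{[(2S)-7-hydroxy-5-methoxy-6-methyl-2-phenylchroman-8-yl]methyl}-5-methoxy-2-phenylchroman-7-ol
Product: 24 (2S)-8-{[(2S)-7-hydroxy-5-methoxy-6-methyl-2-phenylchroman-8-yl]methyl}-5-methoxy-2-phenylchroman-7-ol
Conditions: H2 (1 atm), 10% Pd/C, NaOAc (2 equiv), MeOH/EtOAc, rt
Reagents that add atoms: none
Why: Catalytic hydrodehalogenation removes the aryl bromide under neutral buffered conditions at which the cyclic benzylic ethers of the two chromanes and the diarylmethane are stable, so both (2S) centres are kept.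

**Compound list**

1 | methyl 2,4,6-trihydroxybenzoate | COC(=O)c1c(O)cc(O)cc1O | starting material
2 | methyl 2,6-dihydroxy-4-methoxybenzoate | COC(=O)c1c(O)cc(OC)cc1O | intermediate
3 | methyl 3-[chloro(methoxy)methyl]-2,6-dihydroxy-4-methoxybenzoate | COC(=O)c1c(O)cc(OC)c(C(Cl)OC)c1O | intermediate
4 | methyl 3-formyl-2,6-dihydroxy-4-methoxybenzoate | COC(=O)c1c(O)cc(OC)c(C=O)c1O | intermediate
5 | methyl 2,6-bis(benzyloxy)-3-formyl-4-methoxybenzoate | COC(=O)c1c(OCc2ccccc2)cc(OC)c(C=O)c1OCc1ccccc1 | intermediate
6 | acetophenone | CC(=O)c1ccccc1 | starting material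
7 | methyl 2,6-bis(benzyloxy)-3-(1-hydroxy-3-oxo-3-phenylpropyl)-4-methoxybenzoate (racemic aldol adduct) | COC(=O)c1c(OCc2ccccc2)cc(OC)c(C(O)CC(=O)c2ccccc2)c1OCc1ccccc1 | intermediate
8 | methyl 2,6-bis(benzyloxy)-4-methoxy-3-[(1E)-3-oxo-3-phenylprop-1-en-1-yl]benzoate | COC(=O)c1c(OCc2ccccc2)cc(OC)c(/C=C/C(=O)c2ccccc2)c1OCc1ccccc1 | intermediate
9 | methyl 2,6-dihydroxy-4-methoxy-3-(3-oxo-3-phenylpropyl)benzoate | COC(=O)c1c(O)cc(OC)c(CCC(=O)c2ccccc2)c1O | intermediate
10 | methyl 2,6-dihydroxy-3-[(3R)-3-hydroxy-3-phenylpropyl]-4-methoxybenzoate | COC(=O)c1c(O)cc(OC)c(CC[C@@H](O)c2ccccc2)c1O | intermediate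
11 | methyl (2S)-7-hydroxy-5-methoxy-2-phenylchromane-8-carboxylate | COC(=O)c1c(O)cc(OC)c2c1O[C@H](c1ccccc1)CC2 | intermediate
12 | methyl (2S)-6-[(dimethylamino)methyl]-7-hydroxy-5-methoxy-2-phenylchromane-8-carboxylate | COC(=O)c1c(O)c(CN(C)C)c(OC)c2c1O[C@H](c1ccccc1)CC2 | intermediate
13 | {[(2S)-7-hydroxy-5-methoxy-8-(methoxycarbonyl)-2-phenylchroman-6-yl]methyl}trimethylammonium iodide | COC(=O)c1c(O)c(C[N+](C)(C)C)c(OC)c2c1O[C@H](c1ccccc1)CC2.[I-] | intermediate
14 | methyl (2S)-5-methoxy-6-methylidene-7-oxo-2-phenyl-3,4,6,7-tetrahydro-2H-chromene-8-carboxylate (ortho-quinone methide) | COC(=O)C1=C2O[C@H](c3ccccc3)CCC2=C(OC)C(=C)C1=O | intermediate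
15 | methyl (2S)-7-hydroxy-5-methoxy-6-methyl-2-phenylchromane-8-carboxylate | COC(=O)c1c(O)c(C)c(OC)c2c1O[C@H](c1ccccc1)CC2 | intermediate
16 | (2S)-7-hydroxy-5-methoxy-6-methyl-2-phenylchromane-8-carboxylic acid | O=C(O)c1c(O)c(C)c(OC)c2c1O[C@H](c1ccccc1)CC2 | intermediate
17 | (2S)-5-methoxy-6-methyl-2-phenylchroman-7-ol | COc1c(C)c(O)cc2O[C@H](c3ccccc3)CCc12 | intermediate
18 | (2S)-8-[(dimethylamino)methyl]-5-methoxy-6-methyl-2-phenylchroman-7-ol | COc1c(C)c(O)c(CN(C)C)c2O[C@H](c3ccccc3)CCc12 | intermediate
19 | methyl (2S)-6-bromo-7-hydroxy-5-methoxy-2-phenylchromane-8-carboxylate | COC(=O)c1c(O)c(Br)c(OC)c2c1O[C@H](c1ccccc1)CC2 | intermediate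
20 | (2S)-6-bromo-7-hydroxy-5-methoxy-2-phenylchromane-8-carboxylic acid | O=C(O)c1c(O)c(Br)c(OC)c2c1O[C@H](c1ccccc1)CC2 | intermediate
21 | (2S)-6-bromo-5-methoxy-2-phenylchroman-7-ol | COc1c(Br)c(O)cc2O[C@H](c3ccccc3)CCc12 | intermediate
22 | (2S)-5-methoxy-6-methyl-8-methylidene-2-phenyl-3,4-dihydro-2H-chromen-7(8H)-one (ortho-quinone methide) | COC1=C(C)C(=O)C(=C)C2=C1CC[C@@H](c1ccccc1)O2 | intermediate
23 | (2S)-6-bromo-8-{[(2S)-7-hydroxy-5-methoxy-6-methyl-2-phenylchroman-8-yl]methyl}-5-methoxy-2-phenylchroman-7-ol | COc1c(Br)c(O)c(Cc2c(O)c(C)c(OC)c3c2O[C@H](c2ccccc2)CC3)c2c1CC[C@@H](c1ccccc1)O2 | intermediate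
24 | (2S)-8-{[(2S)-7-hydroxy-5-methoxy-6-methyl-2-phenylchroman-8-yl]methyl}-5-methoxy-2-phenylchroman-7-ol (CNP0114750.1) | COc1cc(O)c(Cc2c(O)c(C)c(OC)c3c2O[C@H](c2ccccc2)CC3)c2c1CC[C@@H](c1ccccc1)O2 | target

**Step count and risks**

Total steps: 15. Longest linear sequence: 13 (steps 1–11, then 14 and 15); the bromo branch (steps 12–13) joins at step 14.

Steps most likely to fail:

Step 14 (quinone methide Michael coupling). The quinone methide may dimerise or be trapped on oxygen, and the diarylmethane can scramble by retro-Michael reaction at 110 °C. The fallback sets out from 15 and comes back at 23. Ester 15 is reduced with LiAlH4 (THF, 0 °C) to the fully substituted ortho-hydroxybenzyl alcohol (2S)-8-(hydroxymethyl)-5-methoxy-6-methyl-2-phenylchroman-7-ol F1. This alkylates C8 of bromophenol 21 in an acid-catalysed Friedel–Crafts benzylation (5 mol% TsOH·H2O, CH2Cl2, 0 °C to rt), so that the former ester carbon becomes the bridge and 23 is reached without steps 10, 11 and 14.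

Step 7 (Mitsunobu ring closure). The phenol is hindered and hydrogen-bonded to the ester, so elimination to the styrene, intermolecular etherification or partial loss of ee can compete. The fallback sets out from 9 and comes back at 11. Keto-phenol 9 is cyclodehydrated (cat. TsOH·H2O, toluene, Dean–Stark) to the enol ether methyl 7-hydroxy-5-methoxy-2-phenyl-4H-chromene-8-carboxylate F2. Its C2=C3 bond is then hydrogenated enantioselectively (H2 50 bar, [Ir(cod)(tBu-PHOX)]BArF, CH2Cl2) to give 11; which ligand enantiomer gives 2S is not assigned here and must be checked by chiral HPLC. This replaces steps 6 and 7.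

Step 9 (reductive deamination to the C6 methyl). The ester-conjugated phenoxide may expel NMe3 slowly, and the quinone methide may dimerise before hydride capture. The fallback sets out from 19 (already made in step 12) and comes back at 15. It is a Suzuki–Miyaura methylation of the aryl bromide with trimethylboroxine (Pd(OAc)2, SPhos, K3PO4, toluene/H2O, 100 °C). It replaces steps 8 and 9 and makes no new compound (F0).

Further compounds
F1 | step 14 | (2S)-8-(hydroxymethyl)-5-methoxy-6-methyl-2-phenylchroman-7-ol | COc1c(C)c(O)c(CO)c2O[C@H](c3ccccc3)CCc12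
F2 | step 7 | methyl 7-hydroxy-5-methoxy-2-phenyl-4H-chromene-8-carboxylate | COC(=O)c1c(O)cc(OC)c2c1OC(c1ccccc1)=CC2
F0 | step 9 | none | none
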